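**Retrosynthetic overview**
1. Key disconnection, carbinol C–O bond. Water adds to the terminal alkene of 11-bromoundec-1-ene (1) by catalytic enantioselective Markovnikov hydration. This gives (S)-11-bromoundecan-2-ol (2) and sets the only stereocentre of the target, 5-[(16S)-16-hydroxyheptadecyl]benzene-1,3-diol.
2. C11–C12 (sp3–sp3). Bromo alcohol 2 is joined to 6-bromohex-1-ene (3) through its Grignard reagent (4; the magnesium alkoxides 5 and 6 stay in the flask), giving (S)-heptadec-16-en-2-ol (7).
3. Aryl–C17 (sp2–sp3). Alkenol 7 and unprotected 5-bromoresorcinol (8) are joined by hydroboration (borane 9) and B-alkyl Suzuki coupling, giving hansfordiol A (10).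
4. No ring is formed. The only ring, the resorcinol, is bought in 8, and no protecting groups are used.

**Notes before the steps**
Assumption: the (1R,2R) ligand is taken to deliver the (S)-alcohol; if the sense of induction is opposite, the equally available (1S,2S) ligand is used.
Catalyst of step 1: Co(ArSalen) is the divalent cobalt chelate C64H78CoN2O2. Its ligand is the dianion of (1R,2R)-N,N'-bis[5-tert-butyl-3-(3,5-di-tert-butylphenyl)-2-hydroxybenzylidene]-1,2-diphenylethane-1,2-diamine, metalated with Co(OAc)2. It is prepared separately and is not counted as a route step.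

**Route**

Step 1
Reactants: 1 11-bromoundec-1-ene
Product: 2 (S)-11-bromoundecan-2-ol
Conditions: Co(ArSalen) (5 mol %), N-fluoro-2,4,6-trimethylpyridinium triflate (1.5 equiv), PhSiH3 (1.5 equiv), H2O (20 equiv), acetone, -10 °C, argon
Reagents that add atoms: water, O
Why: Proposed new method: intermolecular enantioselective Markovnikov hydration of an unactivated 1-alkene by cobalt-hydride hydrogen-atom transfer and radical-polar crossover, in which the N-fluoropyridinium salt oxidises divalent Co(ArSalen) to a trivalent cobalt fluoride, PhSiH3 converts this to the trivalent cobalt hydride, H-atom transfer to the terminal CH2 gives only the secondary C2 radical (hence the 2-ol regiochemistry), divalent cobalt captures the radical reversibly as two rapidly interconverting diastereomeric sec-alkylcobalt complexes, one-electron oxidation gives the cationic tetravalent alkylcobalt, and water displaces cobalt from the rear in an SN2 step with no free cation and so no hydride shift, so that the C–O bond and the (S) centre form together under Curtin-Hammett control because only the diastereomer with CH3 in the narrow slot between the 3,3'-aryl walls and the long chain in the open quadrant is oxidised and displaced quickly (the aryl pi faces also stabilise the cationic transition state), while the primary bromide is inert because no low-valent cobalt is present; the closest known reaction types are the racemic Co(salen)/N-fluoropyridinium/silane Markovnikov hydroalkoxylation of 1-alkenes and its enantioselective intramolecular version, which closes alkenols to 2-methyltetrahydrofurans through the same CH3–CH(Co)–CH2R intermediate.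

Step 2
Reactants: 2 (S)-11-bromoundecan-2-ol; 3 6-bromohex-1-ene
Product: 7 (S)-heptadec-16-en-2-ol, via hex-5-enylmagnesium bromide 4 (not isolated), via bromomagnesium 11-bromoundecan-2-olate 5 (not isolated), via bromomagnesium heptadec-16-en-2-olate 6 (not isolated)
Conditions: 3 (2.5 equiv), Mg, THF, 40 °C; add to 2, THF, -20 °C; Li2CuCl4 (5 mol %), -20 °C to rt; aqueous quench
Reagents that add atoms: none
Why: In this Kochi-type copper-catalysed sp3–sp3 Grignard cross-coupling the first equivalent of 4 only deprotonates the alcohol to the inert alkoxide 5, and the cuprate then displaces the primary bromide by an SN2-type path that touches neither the remote C2 stereocentre nor the terminal alkene.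

Step 3
Reactants: 7 (S)-heptadec-16-en-2-ol; 8 5-bromobenzene-1,3-diol (5-bromoresorcinol)
Product: 10 hansfordiol A (5-[(16S)-16-hydroxyheptadecyl]benzene-1,3-diol), via bis-9-BBN adduct 9 (not isolated)
Conditions: 9-BBN (2.2 equiv), THF, 0 °C to rt; then 8 (1.2 equiv), Pd(OAc)2 (3 mol %), SPhos (6 mol %), 3 M aq K3PO4 (7 equiv), THF, 65 °C; aq NH4Cl
Reagents that add atoms: none
Why: In this anti-Markovnikov hydroboration followed by B-alkyl Suzuki-Miyaura coupling one equivalent of 9-BBN caps the OH as a borinate and the second places boron on terminal C17, the electron-rich SPhos-palladium catalyst inserts into the C–Br bond of 8 (its two OH groups are meta and do not deactivate it), aqueous phosphate triggers alkyl transfer and hydrolyses the O–B bond, and the carbinol stereocentre is a spectator.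

**Compound list**
1 | 11-bromoundec-1-ene | C=CCCCCCCCCCBr | starting material
2 | (S)-11-bromoundecan-2-ol | C[C@H](O)CCCCCCCCCBr | intermediate
3 | 6-bromohex-1-ene | C=CCCCCBr | starting material
4 | hex-5-enylmagnesium bromide | C=CCCCC[Mg]Br | intermediate
5 | bromomagnesium (S)-11-bromoundecan-2-olate | C[C@H](O[Mg]Br)CCCCCCCCCBr | intermediate
6 | bromomagnesium (S)-heptadec-16-en-2-olate | C[C@H](O[Mg]Br)CCCCCCCCCCCCCC=C | intermediate
7 | (S)-heptadec-16-en-2-ol | C[C@H](O)CCCCCCCCCCCCCC=C | intermediate
8 | 5-bromobenzene-1,3-diol | Oc1cc(O)cc(Br)c1 | starting material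
9 | (S)-9-{[17-(9-borabicyclo[3.3.1]nonan-9-yl)heptadecan-2-yl]oxy}-9-borabicyclo[3.3.1]nonane (bis-9-BBN adduct) | C[C@H](OB1C2CCCC1CCC2)CCCCCCCCCCCCCCCB1C2CCCC1CCC2 | intermediate
10 | hansfordiol A, 5-[(16S)-16-hydroxyheptadecyl]benzene-1,3-diol | C[C@H](O)CCCCCCCCCCCCCCCc1cc(O)cc(O)c1 | target

**Totals**
Total step count: 3. Longest linear sequence: 3 (1 → 2 → 7 → 10).

**Three steps most likely to fail**

Step 1 (the proposed new hydration) carries the highest risk.
- Without a tether, the CH3 versus CH2R discrimination may give too low an ee.
- The cobalt hydride may isomerise or hydrogenate the alkene, and fluoride may compete with water.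
- The fallback uses known chemistry, sets out from 1 and comes back at 2. Tsuji-Wacker oxidation of 1 (PdCl2 10 mol %, CuCl, O2 1 atm, DMF/H2O 7:1, rt) makes the same C2–O bond as the ketone 11-bromoundecan-2-one F1.
- A Prelog-selective alcohol dehydrogenase (Rhodococcus ruber ADH-A, NAD+ cat., 2-propanol 15 vol %, phosphate buffer pH 7.5, 30 °C) then delivers hydride to the Re face of F1. This gives 2 in above 99 % ee at the cost of one extra step.

Step 3 (coupling with unprotected phenols) is the second risk.
- The phenoxides of 8 may slow oxidative addition or bind boron.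
- Beta-hydride elimination or protodeboronation may erode the yield.
- The fallback sets out from 7 and comes back at 10, and it replaces the aryl–alkyl coupling by an alkene disconnection. Wittig methylenation of commercial 3,5-bis(benzyloxy)benzaldehyde (MePPh3Br, KOtBu, THF, 0 °C) gives 1,3-bis(benzyloxy)-5-vinylbenzene F2.
- Cross-metathesis of 7 with F2 (2 equiv, second-generation Hoveyda-Grubbs catalyst 5 mol %, CH2Cl2, 40 °C) gives (2S,16E)-17-[3,5-bis(benzyloxy)phenyl]heptadec-16-en-2-ol F3.
- Hydrogenation of F3 (H2 1 atm, Pd/C, EtOH/EtOAc, rt) saturates the alkene and cleaves both benzyl ethers in one operation, giving 10.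

Step 2 (Grignard coupling on a free alcohol) is the third risk.
- Halogen-magnesium exchange or reduction of the bromide may compete.
- A few percent of radical cyclisation can occur while 4 is formed. The resulting saturated by-product cannot hydroborate and is lost after step 3.
- The fallback sets out from 2 and comes back at 7. It replaces magnesium and copper by a palladium-catalysed alkyl-alkyl Suzuki coupling.
- Hexa-1,5-diene (5 equiv) and 9-BBN (THF, 0 °C to rt, excess diene evaporated) give 9-(hex-5-en-1-yl)-9-borabicyclo[3.3.1]nonane F4.
- F4 couples with the primary bromide of 2 (Pd(OAc)2 4 mol %, PCy3 8 mol %, K3PO4·H2O, THF, rt) and tolerates the free alcohol.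

**Further compounds**
F1 | step 1 | 11-bromoundecan-2-one | CC(=O)CCCCCCCCCBr
F2 | step 3 | 1,3-bis(benzyloxy)-5-vinylbenzene | C=Cc1cc(OCc2ccccc2)cc(OCc2ccccc2)c1
F3 | step 3 | (2S,16E)-17-[3,5-bis(benzyloxy)phenyl]heptadec-16-en-2-ol | C[C@H](O)CCCCCCCCCCCCC/C=C/c1cc(OCc2ccccc2)cc(OCc2ccccc2)c1
F4 | step 2 | 9-(hex-5-en-1-yl)-9-borabicyclo[3.3.1]nonane | C=CCCCCB1C2CCCC1CCC2
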